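If partner destroys free catalyst while free catalyst turns substrate over, we can divide the one rate by the other so that time drops out of the reckoning.

| setting | zeta | delta | gamma | alpha | midnight | dusk | spring | autumn |
|---|---|---|---|---|---|---|---|---|
| substrate | 49 mM | 24 mM | 37 mM | 49 mM | 49 mM (fed, over 2.0 h) | 49 mM (in portions, 2, over 2.0 h) | 49 mM | 49 mM |
| partner | 58.8 mM | 58.8 mM | 58.8 mM | 120 mM | 58.8 mM | 58.8 mM | 58.8 mM (fed, over 2.0 h) | 58.8 mM |
| free catalyst | 0.24 mM | 0.24 mM | 0.24 mM | 0.24 mM | 0.24 mM | 0.24 mM | 0.24 mM | 0.24 mM |
| second catalyst | 0.24 mM | 0.24 mM | 0.24 mM | 0.24 mM | 0.24 mM | 0.24 mM | 0.24 mM | 0.24 mM |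
| remark | run made earlier | run made earlier | run made earlier | run made earlier | all else is in the flask from the start; the feed brings no volume worth counting | first portion at the start, last at 2.0 h | all else is in the flask from the start; the feed brings no volume worth counting | everything together at the start |
| time |  |  |  |  | 3.0 h | 3.0 h | 3.0 h | 3.0 h |

| run | time / h | target / % |
|---|---|---|
| zeta | 0.250 | 4.8 |
| zeta | 0.417 | 7.0 |
| zeta | 0.667 | 11.9 |
| zeta | 1.00 | 14.1 |
| zeta | 2.00 | 18.9 |
| zeta | 3.00 | 16.5 |
| delta | 0.200 | 4.2 |
| delta | 0.667 | 13.2 |
| delta | 1.00 | 15.2 |
| delta | 1.50 | 15.5 |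
| delta | 2.50 | 15.9 |
| delta | 3.00 | 17.6 |
| gamma | 0.200 | 3.5 |
| gamma | 0.667 | 11.2 |
| gamma | 1.00 | 15.7 |
| gamma | 1.50 | 15.6 |
| gamma | 2.50 | 14.5 |
| gamma | 3.00 | 16.5 |
| alpha | 0.667 | 7.3 |
| alpha | 1.33 | 8.3 |
| alpha | 2.00 | 8.1 |
| alpha | 2.50 | 9.0 |
| alpha | 3.00 | 9.3 |

(each reading ± 1 percentage point)



* the best flask by amount of target, in percent of the substrate charged; "all alike" if 1.5 percentage points covers them all (midnight / dusk / spring / autumn / all alike)
* amount of target at the end, in percent of the substrate charged, midnight
* amount of target at the end, in percent of the substrate charged, dusk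
* amount of target at the end, in percent of the substrate charged, spring
* amount of target at the end, in percent of the substrate charged, autumn

First question: do the runs look like that? At 3.00 h, zeta with 49 mM of substrate reads 16.5% and delta with 24 mM reads 17.6%, so these two readings differ by 1.1 percentage points between charges a factor 2.04 apart. Alpha, with 120 mM of partner, reads 9.3%, less than zeta.

So let y be the fraction of substrate left, C the free catalyst charged and B the partner. If B holds steady and the free catalyst is lost to it, then −ln y = S·C/B at the end, where S is the selectivity factor, the rate constant of substrate on free catalyst over that of partner. Taking B as alpha's charge and counting the target read as the substrate lost, the alpha reading gives S = 48.8, a value that carries the scatter of that reading.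

Second question: what does S give with partner present from the start? Autumn repeats the zeta recipe, and we reckon 18.1%. Dusk's first portion is half of the charge, so if the last portion meets spent catalyst, we reckon 9.03%. We set no figure for midnight: its substrate enters over 2.0 h, and this reckoning was made for substrate charged at the start.

Third question: how low does B stand in spring? Partner enters at 29.4 mM h⁻¹. If target takes it up one for one at zeta's early 9.41 mM h⁻¹, partner averages 20.0 mM over the feed. That is below the charge, and S, with this mean standing in for a steady B as an estimate, gives 44.3%, above our autumn. Among the flasks we reckoned, spring leads.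

The forecast also names spring, with midnight 7.5%, dusk 9.8%, autumn 17% and spring 27%, which is lower than our figure. Its ground is “Feeding partner keeps the catalyst alive”.

The flasks give midnight 2.65%, dusk 8.36%, autumn 17.0% and spring 52.6%, so spring is best. Mean partner in spring over the first 2.0 h was 16.3 mM, lower than our 20.0 mM. Put into S, that mean gives 51.4%, against 52.6% from the flask.

    substrate + free catalyst → free catalyst + open intermediate (k = 0.673 L mol⁻¹ s⁻¹)
    second catalyst + open intermediate ⇌ catalyst intermediate (K = 340 L mol⁻¹, k = 5.48 L mol⁻¹ s⁻¹)
    partner + catalyst intermediate → second catalyst + target (k = 7.83 L mol⁻¹ s⁻¹)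
    partner + free catalyst → spent catalyst (k = 0.0154 L mol⁻¹ s⁻¹)

For the neighbour of spring with 20 mM of substrate, we scale the uptake of partner with the substrate charge, so partner averages 25.6 mM and S gives 36.8%, below our 44.3% for spring. That neighbour flask gives 46.7%, below spring's 52.6%, with 53.2% of its substrate left.

The numbers in the tables come from a simulation with made-up constants; noise was put on by code.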